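**Retrosynthetic overview**
1. The strategy rests on the carbocycle C1–C10, which holds a cyclodec-5-enone retron: C10 (later =C14H2) as ketone, C4=C5 as alkene, and the bond C2–C3. C6, C7 and C8 fit a cyclohexane ring C5–C10 with all three substituents equatorial.
2. Key disconnection: anionic oxy-Cope ring expansion of a trans-1,2-dialkenylcyclohexanol (ketene acetal on C10, 3-oxyprop-1-en-2-yl on C5) forms C2–C3 and breaks C5–C10.
3. After the expansion: C10 methylenation; C5–O by C15-OH-directed epoxidation from the ring periphery and reductive opening of the epoxy iodide (an attack across the ring from the C2 oxygen would enter on the inner face and give the C5 epimer); C2 ketal closes the O bridge; C8 tiglate; C12 acetal becomes the α-methylene lactone.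
4. Before the expansion: (R)-4-(2,2-dimethoxyethyl)cyclohexenone (organocatalytic Michael/aldol) takes O8 and O6 by two enone/conjugate-borylation rounds and the C3–C4–C15 unit by Suzuki coupling at C5. O6 is tied to C12 as a cyclic acetal, which fixes the lactone regiochemistry.
5. Ring order: cyclohexane (step 3), O6–C12 acetal ring (step 13), ten-membered ring (step 16), C2–O–C5 oxolane bridge (step 22), lactone by oxidation (step 27).

Key step: step 16

Remark: atoms carry the target numbering (C1–C15) in every intermediate; from 19 to 36 the acetal carbon C12 is carried as both anomers (left undefined in the SMILES) because it ends as the lactone carbonyl; the ring-trans C4=C5 alkene of 26–28 (C3 and C6 trans) is Z by the CIP rules because C15 bears oxygen.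

**Step 1**
Reactants: 1 4,4-dimethoxybutanenitrile
Product: 3 4,4-dimethoxybutanal, via aluminium aldimine 2 (not isolated)
Conditions: i-Bu2AlH, CH2Cl2, −78 °C; aq. potassium sodium tartrate
Reagents that add atoms: diisobutylaluminium hydride CC(C)C[AlH]CC(C)C (aluminium of 2); water O
Why: Partial reduction of a nitrile stops at the N-aluminio aldimine, which hydrolyses to the aldehyde on work-up while the acetal is inert to hydride and to the buffered hydrolysis (nitrile-to-aldehyde reduction).

**Step 2**
Reactants: 3 4,4-dimethoxybutanal; 4 but-3-en-2-one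
Product: 5 (2R)-2-(2,2-dimethoxyethyl)-5-oxohexanal
Conditions: (R)-α,α-diphenylprolinol methyl ether (10 mol%), ethyl 3,4-dihydroxybenzoate (20 mol%), neat, 4 °C
Reagents that add atoms: none
Why: Enamine-catalysed asymmetric Michael addition of an aldehyde to a vinyl ketone; the diarylprolinol ether shields one face of the E-enamine, and by the usual steric-shielding model the (R)-catalyst sets C7 as (R), the centre that relays all later ones.

**Step 3**
Reactants: 5 (2R)-2-(2,2-dimethoxyethyl)-5-oxohexanal
Product: 6 (4R)-4-(2,2-dimethoxyethyl)cyclohex-2-en-1-one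
Conditions: LiOH·H2O (cat.), i-PrOH, rt
Reagents that add atoms: none
Why: Intramolecular aldol condensation (methyl ketone enolate onto the aldehyde, then dehydration) closes ring C5–C10; mild base should keep C7, which is no longer α to a carbonyl once the ring exists.

**Step 4**
Reactants: 6 (4R)-4-(2,2-dimethoxyethyl)cyclohex-2-en-1-one
Product: 8 (3S,4R)-4-(2,2-dimethoxyethyl)-3-hydroxycyclohexan-1-one, via boryl ketone 7 (not isolated)
Conditions: B2pin2, CuCl (5 mol%), DPEphos [bis(2-diphenylphosphinophenyl) ether], NaOt-Bu (cat.), MeOH, THF, rt; then NaBO3·4H2O, THF–H2O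
Reagents that add atoms: bis(pinacolato)diboron CC1(C)OB(OC1(C)C)B1OC(C)(C)C(C)(C)O1 (boryl group of 7); sodium perborate [Na+].[O-]OB=O (oxygen)
Why: Copper-catalysed conjugate borylation adds boron to C8 anti to the neighbouring C7 side chain, and perborate oxidation of the C–B bond with retention gives the trans β-hydroxy ketone, which sets C8.

**Step 5**
Reactants: 8 (3S,4R)-4-(2,2-dimethoxyethyl)-3-hydroxycyclohexan-1-one
Product: 9 (3S,4R)-3-[(tert-butyldimethylsilyl)oxy]-4-(2,2-dimethoxyethyl)cyclohexan-1-one
Conditions: t-BuMe2SiCl, imidazole, DMF, rt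
Reagents that add atoms: tert-butyldimethylsilyl chloride CC(C)(C)[Si](C)(C)Cl
Why: Silyl ether protection of the secondary alcohol under non-acidic conditions that leave the dimethyl acetal intact.

**Step 6**
Reactants: 9 (3S,4R)-3-[(tert-butyldimethylsilyl)oxy]-4-(2,2-dimethoxyethyl)cyclohexan-1-one
Product: 10 trimethylsilyl enol ether of 9 toward C5 (C10=C5), tert-butyl{[(1S,6R)-6-(2,2-dimethoxyethyl)-3-(trimethylsilyloxy)cyclohex-3-en-1-yl]oxy}dimethylsilane
Conditions: lithium diisopropylamide, Me3SiCl (internal quench), THF, −78 °C; Et3N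
Reagents that add atoms: chlorotrimethylsilane C[Si](C)(C)Cl
Why: Kinetic enolisation with a hindered amide goes to the C5 methylene, remote from the C8 silyloxy group and its branched neighbour, and the internal silyl quench traps the enol ether before equilibration or β-elimination (regioselective silyl enol ether formation).

**Step 7**
Reactants: 10 trimethylsilyl enol ether (C10=C5)
Product: 11 (4S,5S)-5-[(tert-butyldimethylsilyl)oxy]-4-(2,2-dimethoxyethyl)cyclohex-2-en-1-one (enone C10(=O)–C5=C6)
Conditions: Pd(OAc)2 (1 equiv), MeCN, rt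
Reagents that add atoms: none
Why: Saegusa–Ito oxidation: the palladium enolate at C5 loses the C6 hydride, which moves the unsaturation to the side that still needs O6 and the C5 substituent.

**Step 8**
Reactants: 11 (4S,5S)-5-[(tert-butyldimethylsilyl)oxy]-4-(2,2-dimethoxyethyl)cyclohex-2-en-1-one
Product: 12 (4S,5S)-5-[(tert-butyldimethylsilyl)oxy]-4-(2,2-dimethoxyethyl)-2-iodocyclohex-2-en-1-one (iodine on C5)
Conditions: I2, pyridine–CH2Cl2, 0 °C → rt
Reagents that add atoms: iodine II
Why: α-Iodination of a cycloalkenone by pyridine-mediated addition–elimination puts iodine on C5 under weakly basic conditions that do not enolise toward the silyloxy group.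

**Step 9**
Reactants: 13 2,3-dibromoprop-1-ene
Product: 14 1-{[(2-bromoprop-2-en-1-yl)oxy]methyl}-4-methoxybenzene
Conditions: 4-methoxybenzyl alcohol, NaH, THF, 0 °C → rt
Reagents that add atoms: 4-methoxybenzyl alcohol COc1ccc(CO)cc1
Why: Williamson etherification at the allylic bromide; the vinylic bromide does not react.

**Step 10**
Reactants: 14 1-{[(2-bromoprop-2-en-1-yl)oxy]methyl}-4-methoxybenzene
Product: 15 2-{3-[(4-methoxybenzyl)oxy]prop-1-en-2-yl}-4,4,5,5-tetramethyl-1,3,2-dioxaborolane
Conditions: B2pin2, PdCl2(PPh3)2 (3 mol%), PPh3, KOPh, toluene, 50 °C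
Reagents that add atoms: bis(pinacolato)diboron CC1(C)OB(OC1(C)C)B1OC(C)(C)C(C)(C)O1
Why: Miyaura borylation of an alkenyl bromide with phenoxide as base gives the 1-substituted vinylboronate that carries C3, C4 and C15.

**Step 11**
Reactants: 12 iodoenone; 15 alkenylboronate
Product: 16 (4S,5S)-5-[(tert-butyldimethylsilyl)oxy]-4-(2,2-dimethoxyethyl)-2-{3-[(4-methoxybenzyl)oxy]prop-1-en-2-yl}cyclohex-2-en-1-one
Conditions: PdCl2(dppf) (dppf = 1,1'-bis(diphenylphosphino)ferrocene, 5 mol%), AsPh3, K3PO4, THF–DMF–H2O, rt
Reagents that add atoms: none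
Why: Suzuki–Miyaura coupling of a 2-iodoenone with an alkenylboronate forms C5–C4 under mild base, so the C3–C4–C15 unit enters without enolate chemistry next to the silyloxy group.

**Step 12**
Reactants: 16 cross-conjugated dienone
Product: 18 all-equatorial β-hydroxy ketone (cyclohexanone C10; C5 3-(4-methoxybenzyloxy)prop-1-en-2-yl, C6 OH, C7 CH2CH(OMe)2, C8 OSiMe2t-Bu; 5,6-trans, 6,7-trans, 7,8-trans), via boryl ketone 17 (not isolated)
Conditions: B2pin2, CuCl (10 mol%), DPEphos, NaOt-Bu (cat.), MeOH, THF, rt; then NaBO3·4H2O, THF–H2O, 0 °C → rt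
Reagents that add atoms: bis(pinacolato)diboron CC1(C)OB(OC1(C)C)B1OC(C)(C)C(C)(C)O1 (boryl group of 17); sodium perborate [Na+].[O-]OB=O (oxygen)
Why: A second copper-catalysed conjugate borylation adds boron to C6 anti to the C7 side chain; enolate protonation and equilibration place the C5 alkenyl group equatorial (trans to C6–O), and perborate oxidation with retention gives the alcohol, which sets C6 and C5.

**Step 13**
Reactants: 18 all-equatorial β-hydroxy ketone
Product: 19 trans-fused bicyclic acetal ketone, 4-[(tert-butyldimethylsilyl)oxy]-2-methoxy-7-{3-[(4-methoxybenzyl)oxy]prop-1-en-2-yl}hexahydro-1-benzofuran-6(2H)-one (O6–C12 methyl acetal, both C12 anomers; C5–C8 as in 18)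
Conditions: pyridinium p-toluenesulfonate (cat.), CH2Cl2, 4 Å molecular sieves, rt
Reagents that add atoms: none
Why: Acid-catalysed intramolecular transacetalisation: the C6 hydroxyl displaces one methoxy group of the neighbouring dimethyl acetal to give the trans-fused five-membered methyl acetal, which ties O6 to the future lactone carbon C12 while the silylated C8 oxygen cannot compete.

**Step 14**
Reactants: 20 1,1-diethoxyethene
Product: 22 2-bromo-1,1-diethoxyethene, via dibromide 21 (not isolated)
Conditions: Br2, CH2Cl2–pentane, −78 °C; then Et3N, −78 °C → rt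
Reagents that add atoms: bromine BrBr
Why: Electrophilic bromination of the electron-rich ketene acetal followed by loss of HBr from the adduct with Et3N (addition–elimination, as in the preparation of β-bromovinyl ethers).

**Step 15**
Reactants: 19 bicyclic acetal ketone; 22 2-bromo-1,1-diethoxyethene
Product: 24 1,2-dialkenylcyclohexanol (ring C5–C10; C10 axial OH and equatorial 2,2-diethoxyethenyl C1=C2; C5 equatorial 3-(4-methoxybenzyloxy)prop-1-en-2-yl; O6–C12 methyl acetal trans-fused at C6/C7; C8 equatorial OSiMe2t-Bu), via 2,2-diethoxyvinyllithium 23 (not isolated)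
Conditions: 22, t-BuLi (2 equiv), THF–Et2O, −78 °C; add to 19 pre-stirred with CeCl3, THF, −78 °C; aq. NaHCO3; Et3N-deactivated silica
Reagents that add atoms: tert-butyllithium [Li]C(C)(C)C (lithium of 23)
Why: Bromine–lithium exchange gives the known acetate-equivalent vinyl anion, which adds to the CeCl3-activated ketone from the equatorial side of a chair whose four substituents are equatorial; this gives the axial carbinol with the two alkenyl groups trans-diequatorial and sets C10 (1,2-addition of an organolithium to a ketone).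

**Step 16**
Reactants: 24 1,2-dialkenylcyclohexanol
Product: 26 ten-membered ketone (C10 ketone, C2 diethyl ketal, ring-trans C4=C5 bearing C15H2–O-(4-methoxybenzyl), O6–C12 methyl acetal trans-fused at C6/C7, C8 OSiMe2t-Bu), via potassium enolate 25 (not isolated)
Conditions: KH, 18-crown-6, THF, 0 °C → rt; inverse quench into AcOH–THF, −78 °C
Reagents that add atoms: potassium hydride [K+].[H-] (potassium of 25)
Why: Proposed new method: anionic oxy-Cope ring expansion of trans-1,2-dialkenylcyclohexanols is the closest known reaction type, but a ketene acetal as the 1,5-diene terminus on the carbinol side is untested; the C10 potassium alkoxide of 24 weakens the C5–C10 bond and the [3,3] shift through a chair transition state with both alkenyl groups equatorial forms C2–C3 as C5–C10 breaks, the allyl fragment C5–C4–C3 adding to the acetal carbon C2 of what becomes a β,β-diethoxy enolate, which is polarity-matched. The ten-membered carbocycle is not closed by a cyclisation but arises by four-atom ring expansion of ring C5–C10, giving enolate 25 regiospecifically at C1=C10. No stereocentre is formed: the chair fixes the ring-trans C4=C5 geometry (C3 trans to C6), C5 and C10 lose their stereocentres, and C6, C7 and C8 are untouched. The selectivity needed is the [3,3] shift against alkoxide fragmentation and against loss of ethoxide from C2 or of the C8 silyloxy group from the enolate; the crown-ether-separated alkoxide, the regiospecific C1 enolate and protonation at −78 °C secure it. The ethoxy group cis to C10 is axial in the chair and should slow the shift, so gentle warming may be required.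

**Step 17**
Reactants: 26 ten-membered ketone
Product: 27 C10 methylene compound (C10=C14H2; otherwise as 26)
Conditions: Cp2TiMe2, toluene–THF, 65 °C, dark
Reagents that add atoms: dimethyltitanocene C[Ti](C)(C1C=CC=C1)C1C=CC=C1
Why: Petasis methylenation: the non-basic titanium methylidene converts the C10 ketone into the exocyclic methylene without enolising it toward the C8 silyloxy or C2 ketal groups.

**Step 18**
Reactants: 27 C10 methylene compound
Product: 28 allylic C15 alcohol
Conditions: DDQ, CH2Cl2–pH 7 buffer, 0 °C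
Reagents that add atoms: none
Why: Oxidative cleavage of the 4-methoxybenzyl ether frees the primary allylic alcohol and leaves silyl ether, ketal, acetal and alkenes.

**Step 19**
Reactants: 28 allylic C15 alcohol
Product: 29 4,5-epoxy C15 alcohol (epoxide oxygen on the outer face; C5–O configured as in the target, syn to O6)
Conditions: VO(acac)2 (5 mol%), t-BuOOH (anhydrous, decane), CH2Cl2, 0 °C
Reagents that add atoms: tert-butyl hydroperoxide CC(C)(C)OO
Why: Hydroxyl-directed vanadium-catalysed epoxidation of an allylic alcohol is selective for C4=C5 and delivers oxygen to the peripheral face of the ring-trans alkene; with H6 eclipsing C15 (allylic 1,3-strain) the ring passes over the face anti to O6, so C5 should take oxygen syn to O6, which sets C4 and C5.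

**Step 20**
Reactants: 29 4,5-epoxy C15 alcohol
Product: 30 4,5-epoxy C15 iodide
Conditions: PPh3, I2, imidazole, Et2O–MeCN, 0 °C
Reagents that add atoms: iodine II
Why: Appel-type iodination converts the primary alcohol into the iodide while the imidazole-buffered epoxide stays closed.

**Step 21**
Reactants: 30 4,5-epoxy C15 iodide
Product: 31 C5 allylic alcohol (C4=C15H2; C5–OH as in the target; C2 diethyl ketal)
Conditions: Zn dust (activated), EtOH, 50 °C
Reagents that add atoms: none
Why: Zinc inserts into the C15–I bond and the β-alkoxy organozinc eliminates, opening the epoxide at C4 (reductive transposition of an epoxy iodide to an allylic alcohol); the C5–O bond is not touched, so C5 keeps the configuration of step 19.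

**Step 22**
Reactants: 31 C5 allylic alcohol
Product: 32 bridged methyl ketal (C2(OMe)–O–C5 oxolane bridge)
Conditions: pyridinium p-toluenesulfonate (cat.), MeOH, 0 °C → rt
Reagents that add atoms: methanol CO
Why: Acid-catalysed transketalisation: the C5 hydroxyl adds to the oxocarbenium ion from the C2 ketal (five-membered ring, exo closure), the ketal exchanging much faster than the aldehyde-derived C12 acetal; the bridge can only form on one face, which sets C2.

**Step 23**
Reactants: 32 bridged methyl ketal
Product: 33 C8 alcohol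
Conditions: Bu4NF, THF, rt
Reagents that add atoms: none
Why: Fluoride cleavage of the silyl ether frees the C8 hydroxyl, the only hydroxyl group in the molecule.

**Step 24**
Reactants: 33 C8 alcohol; 34 tiglic acid
Product: 36 C8 tiglate, via mixed anhydride 35 (not isolated)
Conditions: 34, 2,4,6-trichlorobenzoyl chloride, Et3N, toluene, rt; then 33, DMAP, rt
Reagents that add atoms: 2,4,6-trichlorobenzoyl chloride O=C(Cl)c1c(Cl)cc(Cl)cc1Cl (aroyl group of 35)
Why: Yamaguchi esterification acylates the hindered secondary alcohol through the mixed anhydride with retention at C8 and without loss of the E geometry of the tiglate.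

**Step 25**
Reactants: 36 C8 tiglate
Product: 37 C2 hemiketal C12 lactol
Conditions: 1 M HCl–THF (1:4), 0 °C → rt
Reagents that add atoms: water O
Why: Mild aqueous acid hydrolyses the exocyclic methoxy groups of the C2 ketal and the C12 acetal through their cyclic oxocarbenium ions (acetal hydrolysis), giving hemiketal and lactol with both rings kept and the ester untouched.

**Step 26**
Reactants: 37 C2 hemiketal C12 lactol
Product: 38 α-methylene lactol (C11=C13H2)
Conditions: CH2=NMe2+ I−, Et3N, CH2Cl2, rt
Reagents that add atoms: N,N-dimethylmethyleneiminium iodide C=[N+](C)C.[I-]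
Why: Mannich reaction of the open hydroxy-aldehyde form of the lactol with Eschenmoser's salt and elimination of dimethylamine give the α-methylene aldehyde, which closes again to the lactol (aldehyde α-methylenation).

**Step 27**
Reactants: 38 α-methylene lactol
Product: 39 target CNP0307443.2
Conditions: PhI(OAc)2, TEMPO (10 mol%), CH2Cl2, rt
Reagents that add atoms: none
Why: Oxoammonium oxidation of the secondary lactol gives the α-methylene γ-lactone; the tertiary hemiketal hydroxyl cannot be oxidised.

**Compound list**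
1 | 4,4-dimethoxybutanenitrile | N#CCCC(OC)OC | starting material
2 | N-(diisobutylaluminio) aldimine of 4,4-dimethoxybutanal | CC(C)C[Al](CC(C)C)N=CCCC(OC)OC | intermediate
3 | 4,4-dimethoxybutanal | O=CCCC(OC)OC | intermediate
4 | but-3-en-2-one | CC(=O)C=C | starting material
5 | (2R)-2-(2,2-dimethoxyethyl)-5-oxohexanal | O=C[C@@H](CC(OC)OC)CCC(C)=O | intermediate
6 | (4R)-4-(2,2-dimethoxyethyl)cyclohex-2-en-1-one | O=C1C=C[C@@H](CC(OC)OC)CC1 | intermediate
7 | trans-4-(2,2-dimethoxyethyl)-3-(4,4,5,5-tetramethyl-1,3,2-dioxaborolan-2-yl)cyclohexan-1-one | O=C1C[C@H](B2OC(C)(C)C(C)(C)O2)[C@@H](CC(OC)OC)CC1 | intermediate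
8 | (3S,4R)-4-(2,2-dimethoxyethyl)-3-hydroxycyclohexan-1-one | O=C1C[C@H](O)[C@@H](CC(OC)OC)CC1 | intermediate
9 | (3S,4R)-3-[(tert-butyldimethylsilyl)oxy]-4-(2,2-dimethoxyethyl)cyclohexan-1-one | O=C1C[C@H](O[Si](C)(C)C(C)(C)C)[C@@H](CC(OC)OC)CC1 | intermediate
10 | tert-butyl{[(1S,6R)-6-(2,2-dimethoxyethyl)-3-(trimethylsilyloxy)cyclohex-3-en-1-yl]oxy}dimethylsilane | C[Si](C)(C)OC1=CC[C@H](CC(OC)OC)[C@@H](O[Si](C)(C)C(C)(C)C)C1 | intermediate
11 | (4S,5S)-5-[(tert-butyldimethylsilyl)oxy]-4-(2,2-dimethoxyethyl)cyclohex-2-en-1-one | O=C1C=C[C@H](CC(OC)OC)[C@@H](O[Si](C)(C)C(C)(C)C)C1 | intermediate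
12 | (4S,5S)-5-[(tert-butyldimethylsilyl)oxy]-4-(2,2-dimethoxyethyl)-2-iodocyclohex-2-en-1-one | O=C1C(I)=C[C@H](CC(OC)OC)[C@@H](O[Si](C)(C)C(C)(C)C)C1 | intermediate
13 | 2,3-dibromoprop-1-ene | C=C(Br)CBr | starting material
14 | 1-{[(2-bromoprop-2-en-1-yl)oxy]methyl}-4-methoxybenzene | C=C(Br)COCc1ccc(OC)cc1 | intermediate
15 | 2-{3-[(4-methoxybenzyl)oxy]prop-1-en-2-yl}-4,4,5,5-tetramethyl-1,3,2-dioxaborolane | C=C(COCc1ccc(OC)cc1)B1OC(C)(C)C(C)(C)O1 | intermediate
16 | (4S,5S)-5-[(tert-butyldimethylsilyl)oxy]-4-(2,2-dimethoxyethyl)-2-{3-[(4-methoxybenzyl)oxy]prop-1-en-2-yl}cyclohex-2-en-1-one | O=C1C(C(=C)COCc2ccc(OC)cc2)=C[C@H](CC(OC)OC)[C@@H](O[Si](C)(C)C(C)(C)C)C1 | intermediate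
17 | C6-boryl ketone (boron anti to the C7 side chain, C5 alkenyl trans to boron) | O=C1[C@H](C(=C)COCc2ccc(OC)cc2)[C@@H](B2OC(C)(C)C(C)(C)O2)[C@H](CC(OC)OC)[C@@H](O[Si](C)(C)C(C)(C)C)C1 | intermediate
18 | all-equatorial β-hydroxy ketone (C5 alkenyl, C6 OH, C7 CH2CH(OMe)2, C8 OSiMe2t-Bu) | O=C1[C@H](C(=C)COCc2ccc(OC)cc2)[C@@H](O)[C@H](CC(OC)OC)[C@@H](O[Si](C)(C)C(C)(C)C)C1 | intermediate
19 | 4-[(tert-butyldimethylsilyl)oxy]-2-methoxy-7-{3-[(4-methoxybenzyl)oxy]prop-1-en-2-yl}hexahydro-1-benzofuran-6(2H)-one, trans-fused, C12 anomers | O=C1[C@H](C(=C)COCc2ccc(OC)cc2)[C@H]2OC(OC)C[C@@H]2[C@@H](O[Si](C)(C)C(C)(C)C)C1 | intermediate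
20 | 1,1-diethoxyethene | C=C(OCC)OCC | starting material
21 | 1,2-dibromo-1,1-diethoxyethane | BrCC(Br)(OCC)OCC | intermediate
22 | 2-bromo-1,1-diethoxyethene | BrC=C(OCC)OCC | intermediate
23 | 2,2-diethoxyvinyllithium | [Li]C=C(OCC)OCC | intermediate
24 | 1,2-dialkenylcyclohexanol, oxy-Cope precursor (C10 axial OH, equatorial 2,2-diethoxyethenyl; C5 equatorial alkenyl) | O[C@@]1(C=C(OCC)OCC)C[C@H](O[Si](C)(C)C(C)(C)C)[C@H]2CC(OC)O[C@@H]2[C@H]1C(=C)COCc1ccc(OC)cc1 | intermediate
25 | potassium C1=C10 enolate of 26 | [K+].[O-]C1=CC(OCC)(OCC)C/C(COCc2ccc(OC)cc2)=C/[C@H]2OC(OC)C[C@@H]2[C@@H](O[Si](C)(C)C(C)(C)C)C1 | intermediate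
26 | ten-membered ketone, oxy-Cope product (C10 ketone, C2 diethyl ketal, ring-trans C4=C5) | O=C1CC(OCC)(OCC)C/C(COCc2ccc(OC)cc2)=C/[C@H]2OC(OC)C[C@@H]2[C@@H](O[Si](C)(C)C(C)(C)C)C1 | intermediate
27 | C10 methylene compound | C=C1CC(OCC)(OCC)C/C(COCc2ccc(OC)cc2)=C/[C@H]2OC(OC)C[C@@H]2[C@@H](O[Si](C)(C)C(C)(C)C)C1 | intermediate
28 | allylic C15 alcohol | C=C1CC(OCC)(OCC)C/C(CO)=C/[C@H]2OC(OC)C[C@@H]2[C@@H](O[Si](C)(C)C(C)(C)C)C1 | intermediate
29 | 4,5-epoxy C15 alcohol | C=C1CC(OCC)(OCC)C[C@@]2(CO)O[C@@H]2[C@H]2OC(OC)C[C@@H]2[C@@H](O[Si](C)(C)C(C)(C)C)C1 | intermediate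
30 | 4,5-epoxy C15 iodide | C=C1CC(OCC)(OCC)C[C@@]2(CI)O[C@@H]2[C@H]2OC(OC)C[C@@H]2[C@@H](O[Si](C)(C)C(C)(C)C)C1 | intermediate
31 | C5 allylic alcohol with C4=C15 methylene | C=C1CC(OCC)(OCC)CC(=C)[C@H](O)[C@H]2OC(OC)C[C@@H]2[C@@H](O[Si](C)(C)C(C)(C)C)C1 | intermediate
32 | bridged methyl ketal (C2(OMe)–O–C5), C8 silyl ether | C=C1C[C@H](O[Si](C)(C)C(C)(C)C)[C@H]2CC(OC)O[C@@H]2[C@H]2O[C@@](OC)(C1)CC2=C | intermediate
33 | bridged methyl ketal, C8 alcohol | C=C1C[C@H](O)[C@H]2CC(OC)O[C@@H]2[C@H]2O[C@@](OC)(C1)CC2=C | intermediate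
34 | tiglic acid, (E)-2-methylbut-2-enoic acid | C/C=C(\C)C(=O)O | starting material
35 | tiglic 2,4,6-trichlorobenzoic anhydride | C/C=C(\C)C(=O)OC(=O)c1c(Cl)cc(Cl)cc1Cl | intermediate
36 | bridged methyl ketal, C8 tiglate | C=C1C[C@H](OC(=O)/C(C)=C/C)[C@H]2CC(OC)O[C@@H]2[C@H]2O[C@@](OC)(C1)CC2=C | intermediate
37 | C2 hemiketal, C12 lactol, C8 tiglate | C=C1C[C@H](OC(=O)/C(C)=C/C)[C@H]2CC(O)O[C@@H]2[C@H]2O[C@@](O)(C1)CC2=C | intermediate
38 | α-methylene lactol | C=C1C[C@H](OC(=O)/C(C)=C/C)[C@H]2C(=C)C(O)O[C@@H]2[C@H]2O[C@@](O)(C1)CC2=C | intermediate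
39 | CNP0307443.2 | C=C1C[C@H](OC(=O)/C(C)=C/C)[C@H]2C(=C)C(=O)O[C@@H]2[C@H]2O[C@@](O)(C1)CC2=C | target

Total step count: 27 steps. Longest linear sequence: 24 steps (1–8, 11–13, 15–27, from 4,4-dimethoxybutanenitrile).

**Three steps most likely to fail**

First, the key step, step 16, which bears the label for a proposed new method. The [3,3] shift may be too slow with the electron-rich ketene acetal terminus and its axial ethoxy group, so that fragmentation of the alkoxide, or loss of ethoxide from the enolate before the quench, takes over. The fallback is the known acetylenic anionic oxy-Cope ring expansion, with the C2 oxygen put in afterwards; it sets out from 19 and comes back to the route at 32. Ethynylmagnesium bromide with CeCl3 in THF at −78 °C should add to 19 from the equatorial side and give the 1-ethynyl carbinol F1. KH and 18-crown-6 in THF should rearrange it, and protonation of the allenolate should give the cyclodeca-2,5-dienone F2, whose C1=C2 geometry does not matter. Nucleophilic epoxidation of the enone with t-BuOOH and catalytic DBU at 0 °C should give the C1–C2 epoxy ketone F3, and Cp2TiMe2 should methylenate C10 to the C10-methylene C1–C2 oxirane F4. Pd2(dba)3 (zerovalent palladium), PBu3 and HCO2H–Et3N should hydrogenolyse the allylic C1–O bond and leave the C2 alcohol F5, which Dess–Martin periodinane buffered with NaHCO3 should oxidise to the C2 ketone F6. HC(OMe)3, MeOH and pyridinium p-toluenesulfonate should then give the C2 dimethyl ketal F7; methanol is chosen over ethanol so that exchange at the C12 methyl acetal changes nothing. The conditions of steps 18 to 21 should carry this compound on through the allylic C15 alcohol F8, the 4,5-epoxy C15 alcohol F9 and the 4,5-epoxy C15 iodide F10 to the C5 allylic alcohol F11, and the conditions of step 22 should close the bridge and give 32, which carries a methoxy group on C2 in either series.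

Second, step 19. Facial selectivity may be poor if the epoxidation runs through the ring-flipped conformer of the ten-membered ring, and trace acid could open the epoxide across the ring; either process would leave the wrong configuration at C5 after step 21. The fallback sets C5 by reagent control instead of substrate control; it sets out from 31, taken as the C5 mixture then obtained, and comes back to the route at 31. Dess–Martin periodinane buffered with NaHCO3 should give the C5 enone F12, which has no stereocentre at C5. Corey–Bakshi–Shibata reduction with (S)-2-methyl-CBS-oxazaborolidine and catecholborane in toluene at −78 °C, in which the alkenyl carbon C4 acts as the large group, should return 31 as the single C5 epimer.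

Third, step 12. Conjugate borylation of the α-branched dienone may be sluggish, the new C6 oxygen may be lost by β-elimination during oxidation or equilibration, and the C4=C3 alkene may move into conjugation. The fallback replaces the boron chemistry by epoxide chemistry; it sets out from 16 and comes back to the route at 18. Nucleophilic epoxidation with t-BuOOH and DBU, anti to the C7 side chain, should give the 5,6-epoxy ketone F13. SmI2 in THF–MeOH at −78 °C should cleave the C5–O bond next to the carbonyl group, and protonation of the samarium enolate at C5 should return 18.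

**Further compounds**
F1 | step 16 | 1-ethynyl carbinol (C10 axial OH, equatorial ethynyl; otherwise as 24) | O[C@@]1(C#C)C[C@H](O[Si](C)(C)C(C)(C)C)[C@H]2CC(OC)O[C@@H]2[C@H]1C(=C)COCc1ccc(OC)cc1
F2 | step 16 | cyclodeca-2,5-dienone (C10 ketone, C1=C2, ring-trans C4=C5) | O=C1C=CC/C(COCc2ccc(OC)cc2)=C/[C@H]2OC(OC)C[C@@H]2[C@@H](O[Si](C)(C)C(C)(C)C)C1
F3 | step 16 | C1–C2 epoxy ketone | O=C1C2OC2C/C(COCc2ccc(OC)cc2)=C/[C@H]2OC(OC)C[C@@H]2[C@@H](O[Si](C)(C)C(C)(C)C)C1
F4 | step 16 | C10-methylene C1–C2 oxirane | C=C1C2OC2C/C(COCc2ccc(OC)cc2)=C/[C@H]2OC(OC)C[C@@H]2[C@@H](O[Si](C)(C)C(C)(C)C)C1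
F5 | step 16 | C2 alcohol | C=C1CC(O)C/C(COCc2ccc(OC)cc2)=C/[C@H]2OC(OC)C[C@@H]2[C@@H](O[Si](C)(C)C(C)(C)C)C1
F6 | step 16 | C2 ketone | C=C1CC(=O)C/C(COCc2ccc(OC)cc2)=C/[C@H]2OC(OC)C[C@@H]2[C@@H](O[Si](C)(C)C(C)(C)C)C1
F7 | step 16 | C2 dimethyl ketal (otherwise as 27) | C=C1CC(OC)(OC)C/C(COCc2ccc(OC)cc2)=C/[C@H]2OC(OC)C[C@@H]2[C@@H](O[Si](C)(C)C(C)(C)C)C1
F8 | step 16 | allylic C15 alcohol, C2 dimethyl ketal (otherwise as 28) | C=C1CC(OC)(OC)C/C(CO)=C/[C@H]2OC(OC)C[C@@H]2[C@@H](O[Si](C)(C)C(C)(C)C)C1
F9 | step 16 | 4,5-epoxy C15 alcohol, C2 dimethyl ketal (otherwise as 29) | C=C1CC(OC)(OC)C[C@@]2(CO)O[C@@H]2[C@H]2OC(OC)C[C@@H]2[C@@H](O[Si](C)(C)C(C)(C)C)C1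
F10 | step 16 | 4,5-epoxy C15 iodide, C2 dimethyl ketal (otherwise as 30) | C=C1CC(OC)(OC)C[C@@]2(CI)O[C@@H]2[C@H]2OC(OC)C[C@@H]2[C@@H](O[Si](C)(C)C(C)(C)C)C1
F11 | step 16 | C5 allylic alcohol, C2 dimethyl ketal (otherwise as 31) | C=C1CC(OC)(OC)CC(=C)[C@H](O)[C@H]2OC(OC)C[C@@H]2[C@@H](O[Si](C)(C)C(C)(C)C)C1
F12 | step 19 | C5 enone (C5 ketone conjugated with C4=C15) | C=C1CC(OCC)(OCC)CC(=C)C(=O)[C@H]2OC(OC)C[C@@H]2[C@@H](O[Si](C)(C)C(C)(C)C)C1
F13 | step 12 | 5,6-epoxy ketone (oxygen anti to the C7 side chain) | O=C1[C@@]2(C(=C)COCc3ccc(OC)cc3)O[C@H]2[C@H](CC(OC)OC)[C@@H](O[Si](C)(C)C(C)(C)C)C1
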